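## Retrosynthetic overview

1. Numbering used throughout: C1 methacrylate carbinol, C2 CH2, C3 isobutyrate carbinol, C4 quaternary C(CH3), C5 CH next to the C6 ketone, C7=C8(CH3), C9 and C10 the other two cyclobutane CH, C11 CMe2. Rings: cyclobutane C4-C5-C10-C9, cyclohexenone C5-C6-C7-C8-C9-C10, cycloheptane C1-C2-C3-C4-C5-C10-C11.
2. Feature that carries the plan: the oxygen on C1 and the C6 carbonyl are 1,5-related over C11, C10 and C5. The cycloheptane can therefore be read as the retro-aldol product of a cyclobutanol C1-C5-C10-C11 fused to a cyclopentane C1-C2-C3-C4-C5, and the two neopentylic bonds C1-C11 and C5-C10 fall to one [2+2] photocycloaddition.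
3. Late disconnections: first the two esters, then C4-C9 of the permanent cyclobutane, traced to a lower-face C3,C4-epoxide attacked by C9 of the C6 silyl dienol ether of a cis-fused himachalenone. The epoxide comes from a C3=C4 alkene (syn dehydration) and the C1 carbinol from a reduction directed by the C3 hydroxyl.
4. Key disconnection: a de Mayo sequence on enol acetate 11 makes C5-C10 and C1-C11, then cleaves C1-C5. Compound 11 comes from (R)-4-silyloxycyclopentenone 7 by methyl cuprate addition, aldol capture with Z-dienal 6, oxidation and enol acetylation.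
5. Ring order: cyclopentane (bought), cyclohexenone plus temporary cyclobutane (light), cycloheptane (fragmentation), permanent cyclobutane (epoxide opening).

Key step: step 8

Remark: "lower face" means the face of the seven-membered ring that carries H5 and H10, and "upper face" the face that carries C6 and C9. Stereodescriptors refer to the overview numbering.

## Route

Step 1
Reactants: 1 methyl propiolate; 2 1-bromo-3-methylbut-2-ene (prenyl bromide)
Product: 3 methyl 6-methylhept-5-en-2-ynoate
Conditions: CuI (10 mol %), K2CO3 (1.5 equiv), nBu4NI (10 mol %), DMF, 23 °C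
Reagents that add atoms: none
Why: Copper-catalysed allylation of a terminal alkyne: the copper acetylide of the acidic propiolate displaces the primary allylic bromide at its unsubstituted end (SN2), and carbonate is too weak a base to pull the skipped enyne into conjugation.

Step 2
Reactants: 3 methyl 6-methylhept-5-en-2-ynoate
Product: 4 methyl (2Z)-3,6-dimethylhepta-2,5-dienoate
Conditions: Me2CuLi (1.2 equiv), THF, −78 °C; MeOH, −78 °C
Reagents that add atoms: lithium dimethylcuprate, [Li+].C[Cu-]C
Why: Syn carbocupration of a 2-alkynoate: methyl and copper add to the same side of the triple bond and cold protonation keeps that geometry, so the C9 chain ends up cis to the ester carbon C6 (2Z).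

Step 3
Reactants: 4 methyl (2Z)-3,6-dimethylhepta-2,5-dienoate
Product: 5 (2Z)-3,6-dimethylhepta-2,5-dien-1-ol
Conditions: iBu2AlH (2.3 equiv), CH2Cl2, −78 °C; aq. potassium sodium tartrate
Reagents that add atoms: none
Why: Aluminium hydride 1,2-reduction of an enoate to the allylic alcohol, which touches neither the Z double bond nor the skipped diene.

Step 4
Reactants: 5 (2Z)-3,6-dimethylhepta-2,5-dien-1-ol
Product: 6 (2Z)-3,6-dimethylhepta-2,5-dienal
Conditions: TEMPO (10 mol %), PhI(OAc)2 (1.1 equiv), MeCN/pH 7 phosphate buffer, 0 °C
Reagents that add atoms: none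
Why: Oxoammonium (TEMPO) oxidation of a primary allylic alcohol in buffered medium, the standard way to reach Z-enals of the neral type without Z-to-E isomerisation or migration of the skipped double bond.

Step 5
Reactants: 7 (4R)-4-(tert-butyldimethylsilyloxy)cyclopent-2-en-1-one; 6 (2Z)-3,6-dimethylhepta-2,5-dienal
Product: 9 (2S,3R,4R)-4-(tert-butyldimethylsilyloxy)-2-[(2Z)-1-hydroxy-3,6-dimethylhepta-2,5-dienyl]-3-methylcyclopentan-1-one (carbinol epimers), via lithium enolate 8 (not isolated)
Conditions: Me2CuLi (1.1 equiv), Et2O, −78 °C; then 6 (1.2 equiv), THF, −78 °C; AcOH, −78 °C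
Reagents that add atoms: lithium dimethylcuprate, [Li+].C[Cu-]C
Why: Three-component coupling (cuprate 1,4-addition, then aldol capture): methyl adds anti to the silyloxy group and sets C4, and the regiodefined enolate 8 is intercepted at C5 anti to the new methyl before it can equilibrate towards C2 and expel silanolate; the carbinol mixture at C6 is erased in step 6.

Step 6
Reactants: 9 aldol adduct
Product: 10 (3R,4R)-4-(tert-butyldimethylsilyloxy)-2-[(2Z)-3,6-dimethylhepta-2,5-dienoyl]-3-methylcyclopentan-1-one (enolised 1,3-diketone)
Conditions: IBX (1.5 equiv), DMSO, 23 °C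
Reagents that add atoms: none
Why: IBX oxidation of a β-hydroxy ketone to the β-diketone, a neutral method that avoids retro-aldol cleavage and leaves the silyl ether and both alkenes alone.

Step 7
Reactants: 10 1,3-diketone
Product: 11 (3R,4R)-4-(tert-butyldimethylsilyloxy)-2-[(2Z)-3,6-dimethylhepta-2,5-dienoyl]-3-methylcyclopent-1-en-1-yl acetate
Conditions: AcCl (1.3 equiv), pyridine (3 equiv), CH2Cl2, 0 °C
Reagents that add atoms: acetyl chloride, CC(=O)Cl
Why: O-acylation of an enolised 2-acylcyclopentanone: the ring oxygen is acetylated because C6=O then stays conjugated with C7=C8, whereas the exocyclic enol acetate would press its acetoxy group or dienyl chain against the C4 methyl branch (allylic strain).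

Step 8
Reactants: 11 enol acetate
Product: 14 cis-fused (3R,4R,5R,10S)-3-(tert-butyldimethylsilyloxy)himachal-7-ene-1,6-dione, via photoadduct acetate 12 (not isolated), via cyclobutanol 13 (not isolated)
Conditions: hν (medium-pressure Hg lamp, Pyrex, λ > 300 nm), degassed MeCN (2 mM), 0 °C; then K2CO3 (0.3 equiv), MeOH, 0 °C, same flask
Reagents that add atoms: none
Why: Intramolecular de Mayo reaction: the excited β-acetoxy enone C1=C5-C6=O bonds C5 to C10, the resulting 1,4-biradical (α-acetoxy radical at C1, tertiary radical at C11) couples C1 to C11 after spin inversion, and methanolysis of the tertiary acetate of 12 frees cyclobutanol 13, whose C1-C5 bond breaks by retro-aldol reaction because C5 carries the C6 acyl group and the four-membered ring is strained. The closest known reaction type is the photocycloaddition–fragmentation of enol esters and enol carbonates of 2-acylcyclopentanones that carry a tethered alkene, which gives fused cycloheptane 1,5-diketones. The cyclohexenone closes 6-exo-trig over the four-atom tether C6-C7-C8-C9 (straight, not crossed, because tether length and the Z C7=C8 bond put C10 and not C11 next to C5), the temporary cyclobutane closes by radical–radical coupling, and the cycloheptane arises by two-carbon ring expansion rather than by a closure. C10 is controlled by the C4 methyl group, since C10 reaches C5 on the ring face anti to this vicinal substituent (as electrophiles do with 3-substituted cyclopentanone enolates) and the cis 6/4 fusion forced by the tether then fixes H10; C5 is reset when the liberated enolate is protonated on the face away from the quaternary C11, which gives the cis 6/7 fusion and stays correctable by base. The step needs the ring-enol tautomer, which the acetate locks (the exocyclic enol would close a five-membered ring), and it needs the Z-dienoyl geometry: light interconverts the Z and E isomers and only Z can close, so E is drained through the photoequilibrium, while reversible photoenolisation at C9 is harmless in base-free aprotic solvent. Short, cold methanolysis with substoichiometric K2CO3 keeps the new β-silyloxy ketone (C1/C3) from eliminating.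

Step 9
Reactants: 14 silyloxy dione
Product: 15 (3R,4R,5R,10S)-3-hydroxy-cis-himachal-7-ene-1,6-dione
Conditions: HF·pyridine, THF, 0 → 23 °C
Reagents that add atoms: none
Why: Fluoride-driven silyl ether cleavage in a weakly acidic medium, which spares the β-hydroxy ketone from retro-aldol cleavage and β-elimination and does not epimerise C5.

Step 10
Reactants: 15 hydroxy dione
Product: 16 (1R,3R,4R,5R,10S)-1,3-dihydroxy-cis-himachal-7-en-6-one (1,3-trans diol)
Conditions: Me4NBH(OAc)3 (5 equiv), MeCN/AcOH (1:1), −20 °C
Reagents that add atoms: none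
Why: Saksena–Evans hydroxyl-directed reduction: the borohydride exchanges an acetate for the lower-face C3-OH and delivers hydride to C1 from that same face, so the new C1-OH stands on the upper face (1,3-trans, 1R), and the untethered C6 enone is not reduced by this mild reagent.

Step 11
Reactants: 16 diol
Product: 17 3-O-triethylsilyl ether of 16
Conditions: Et3SiCl (1.05 equiv), imidazole (2 equiv), CH2Cl2, −20 °C
Reagents that add atoms: chlorotriethylsilane, CC[Si](Cl)(CC)CC
Why: Sterically selective silylation: C3-OH has a tertiary neighbour (C4) whereas C1-OH is neopentylic (next to C11), so one equivalent of chlorosilane at low temperature should take only C3-OH.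

Step 12
Reactants: 17 monosilyl ether
Product: 18 1-O-methacrylate of 17
Conditions: methacrylic anhydride (3 equiv), DMAP (0.5 equiv), Et3N (4 equiv), BHT (trace), CH2Cl2, 35 °C
Reagents that add atoms: methacrylic anhydride, C=C(C)C(=O)OC(=O)C(C)=C
Why: DMAP-catalysed acyl transfer to the only free, hindered hydroxyl group, with retention at C1; the amine bases are too weak to enolise C5.

Step 13
Reactants: 18 silyl ether methacrylate
Product: 19 (1R,3R,4R,5R,10S)-3-hydroxy-1-methacryloyloxy-cis-himachal-7-en-6-one
Conditions: PPTS (0.2 equiv), MeOH, 0 °C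
Reagents that add atoms: none
Why: Acid-catalysed methanolysis of a triethylsilyl ether, mild enough to leave the methacrylate, the enone and C5 untouched.

Step 14
Reactants: 19 C3 alcohol
Product: 21 (1R,5R,10S)-1-methacryloyloxy-cis-himachala-3,7-dien-6-one, via sulfamate ester 20 (not isolated)
Conditions: Burgess reagent MeO2CN(−)SO2N(+)Et3 (2 equiv), toluene, 23 → 50 °C
Reagents that add atoms: none
Why: Burgess dehydration (thermal syn elimination): because methyl was delivered trans to the C3 oxygen, H4 is cis to the sulfamate in 20 and is taken in preference to the cis hydrogen on C2 (the more substituted alkene, as with trans-2-methylcycloalkanols), and the neutral medium keeps the new β,γ-double bond from moving into conjugation with C6=O.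

Step 15
Reactants: 21 dienone
Product: 22 (1R,3R,4S,5R,10S)-3,4-epoxy-1-methacryloyloxy-cis-himachal-7-en-6-one (oxygen on the lower face)
Conditions: DMDO (1.1 equiv, acetone solution), CH2Cl2, −20 °C
Reagents that add atoms: dimethyldioxirane, CC1(C)OO1
Why: Neutral dioxirane epoxidation: the electron-rich trisubstituted C3=C4 bond reacts much faster than the enone and methacrylate alkenes, and oxygen arrives on the convex lower face, away from C6 on C5 and from the C1 ester, which sets C3 (R) and C4 (S).

Step 16
Reactants: 22 epoxy enone
Product: 23 C6 tert-butyldimethylsilyl dienol ether of 22 (C6=C7 and C8=C9)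
Conditions: TBSOTf (1.3 equiv), Et3N (2.5 equiv), CH2Cl2, −78 °C; cold aq. NaHCO3
Reagents that add atoms: tert-butyldimethylsilyl trifluoromethanesulfonate, CC(C)(C)[Si](C)(C)OS(=O)(=O)C(F)(F)F
Why: Soft enolisation (silyl triflate/amine): O-silylation of the enone and loss of a γ-proton from C9 give the through-conjugated homoannular dienol ether, the α'-hydrogen on C5 being tertiary and shielded by the fully substituted C4, while excess amine at −78 °C keeps the silyl triflate from opening the epoxide.

Step 17
Reactants: 23 epoxy silyl dienol ether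
Product: 25 (1R,3R,4R,5R,9R,10S)-3-hydroxy-1-methacryloyloxylongipin-7-en-6-one (target skeleton with free C3-OH), via silyl ether 24 (not isolated)
Conditions: TBSOTf (0.2 equiv), 2,6-di-tert-butyl-4-methylpyridine (0.3 equiv), CH2Cl2, −78 → −40 °C; then HF·pyridine, THF, 0 → 23 °C, same flask
Reagents that add atoms: none
Why: Proposed new method: the silyl triflate silylates the epoxide oxygen so that the tertiary C4-O bond lengthens, and the γ-carbon C9 of the dienol ether, held above C4 by the cis ring fusion and thus anti to the lower-face oxygen, attacks C4 with inversion in a 4-exo-tet vinylogous Mukaiyama-type alkylation that sets C4 and C9 (the only geometry the one-atom bridge allows) and keeps the C3-O configuration; silyl loss from the resulting oxocarbenium ion regenerates the catalyst, and epoxide strain release plus enone formation pay for the cyclobutane; the closest known reaction types are Lewis acid mediated openings of epoxides by tethered silyl enol ethers (five- and six-membered rings), γ-selective SN1-type alkylations of silyl dienol ethers, and the pinyl-type closure of an exocyclic cation onto a 1,3-related ring alkene.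

Step 18
Reactants: 25 tricyclic alcohol
Product: 26 target CNP0214356.1
Conditions: isobutyric anhydride (3 equiv), DMAP (0.5 equiv), Et3N (4 equiv), CH2Cl2, 35 °C
Reagents that add atoms: isobutyric anhydride, CC(C)C(=O)OC(=O)C(C)C
Why: DMAP-catalysed esterification of the remaining hindered C3 hydroxyl with retention; C5 and C9 are now bridgeheads and can no longer epimerise.

## Compound list

1 | methyl propiolate | C#CC(=O)OC | starting material
2 | 1-bromo-3-methylbut-2-ene | CC(C)=CCBr | starting material
3 | methyl 6-methylhept-5-en-2-ynoate | COC(=O)C#CCC=C(C)C | intermediate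
4 | methyl (2Z)-3,6-dimethylhepta-2,5-dienoate | COC(=O)/C=C(/C)CC=C(C)C | intermediate
5 | (2Z)-3,6-dimethylhepta-2,5-dien-1-ol | OC/C=C(/C)CC=C(C)C | intermediate
6 | (2Z)-3,6-dimethylhepta-2,5-dienal | O=C/C=C(/C)CC=C(C)C | intermediate
7 | (4R)-4-(tert-butyldimethylsilyloxy)cyclopent-2-en-1-one | O=C1C=C[C@H](O[Si](C)(C)C(C)(C)C)C1 | starting material
8 | lithium (3R,4R)-4-(tert-butyldimethylsilyloxy)-3-methylcyclopent-1-en-1-olate | [Li+].[O-]C1=C[C@@H](C)[C@H](O[Si](C)(C)C(C)(C)C)C1 | intermediate
9 | aldol adduct, 2,3-trans-3,4-trans, carbinol epimers | O=C1C[C@@H](O[Si](C)(C)C(C)(C)C)[C@H](C)[C@H]1C(O)/C=C(/C)CC=C(C)C | intermediate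
10 | 2-dienoyl-3-methyl-4-silyloxycyclopentanone (enolised) | O=C1C[C@@H](O[Si](C)(C)C(C)(C)C)[C@H](C)C1C(=O)/C=C(/C)CC=C(C)C | intermediate
11 | ring enol acetate, photochemical precursor | CC(=O)OC1=C(C(=O)/C=C(/C)CC=C(C)C)[C@@H](C)[C@H](O[Si](C)(C)C(C)(C)C)C1 | intermediate
12 | photoadduct acetate (cyclobutane C1-C5-C10-C11 anti to the C4 methyl, 5/4 and 6/4 fusions cis) | CC(=O)O[C@]12C[C@@H](O[Si](C)(C)C(C)(C)C)[C@H](C)[C@@]1(C(=O)C=C(C)C3)[C@H]3C2(C)C | intermediate
13 | cyclobutanol from 12 | O[C@]12C[C@@H](O[Si](C)(C)C(C)(C)C)[C@H](C)[C@@]1(C(=O)C=C(C)C3)[C@H]3C2(C)C | intermediate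
14 | cis-fused 3-silyloxyhimachal-7-ene-1,6-dione | O=C1C[C@@H](O[Si](C)(C)C(C)(C)C)[C@H](C)[C@@H]2C(=O)C=C(C)C[C@@H]2C1(C)C | intermediate
15 | 3-hydroxy dione | O=C1C[C@@H](O)[C@H](C)[C@@H]2C(=O)C=C(C)C[C@@H]2C1(C)C | intermediate
16 | 1,3-trans diol | O[C@@H]1C[C@@H](O)[C@H](C)[C@@H]2C(=O)C=C(C)C[C@@H]2C1(C)C | intermediate
17 | 3-O-triethylsilyl ether | O[C@@H]1C[C@@H](O[Si](CC)(CC)CC)[C@H](C)[C@@H]2C(=O)C=C(C)C[C@@H]2C1(C)C | intermediate
18 | 1-O-methacrylate 3-O-triethylsilyl ether | C=C(C)C(=O)O[C@@H]1C[C@@H](O[Si](CC)(CC)CC)[C@H](C)[C@@H]2C(=O)C=C(C)C[C@@H]2C1(C)C | intermediate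
19 | 1-O-methacrylate with free C3-OH | C=C(C)C(=O)O[C@@H]1C[C@@H](O)[C@H](C)[C@@H]2C(=O)C=C(C)C[C@@H]2C1(C)C | intermediate
20 | C3 N-(methoxycarbonyl)sulfamate ester, triethylammonium salt | C=C(C)C(=O)O[C@@H]1C[C@@H](OS(=O)(=O)[N-]C(=O)OC)[C@H](C)[C@@H]2C(=O)C=C(C)C[C@@H]2C1(C)C.CC[NH+](CC)CC | intermediate
21 | C3=C4 alkene | C=C(C)C(=O)O[C@@H]1CC=C(C)[C@@H]2C(=O)C=C(C)C[C@@H]2C1(C)C | intermediate
22 | lower-face C3,C4-epoxide | C=C(C)C(=O)O[C@@H]1C[C@H]3O[C@@]3(C)[C@@H]2C(=O)C=C(C)C[C@@H]2C1(C)C | intermediate
23 | epoxy silyl dienol ether | C=C(C)C(=O)O[C@@H]1C[C@H]3O[C@@]3(C)[C@@H]2C(O[Si](C)(C)C(C)(C)C)=CC(C)=C[C@@H]2C1(C)C | intermediate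
24 | tricyclic C3 silyl ether | C=C(C)C(=O)O[C@@H]1C[C@@H](O[Si](C)(C)C(C)(C)C)[C@@]2(C)[C@@H]3C(=O)C=C(C)[C@H]2[C@@H]3C1(C)C | intermediate
25 | tricyclic C3 alcohol | C=C(C)C(=O)O[C@@H]1C[C@@H](O)[C@@]2(C)[C@@H]3C(=O)C=C(C)[C@H]2[C@@H]3C1(C)C | intermediate
26 | CNP0214356.1 | C=C(C)C(=O)O[C@@H]1C[C@@H](OC(=O)C(C)C)[C@@]2(C)[C@@H]3C(=O)C=C(C)[C@H]2[C@@H]3C1(C)C | target

## Step count and risks

Total step count: 18. Longest linear sequence: 18 steps (1 and 2 to 26; enone 7 enters at step 5).

**Step 17 (C4-C9 closure).**
- What may go wrong: once the C4-O bond is ionised, three processes may outrun the strained four-membered closure. These are loss of H5 or of a methyl proton, and a 1,2-hydride shift from C3 (Meinwald rearrangement). Any dienol ether that carries the exocyclic C8=CH2 bond cannot close at all.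
- Fallback (anionic instead of cationic bond formation, known chemistry): it sets out from 23 and comes back at 25.
- Treatment of 23 with (Me2N)3S(+) Me3SiF2(−) in THF from −78 to 0 °C cleaves the silyl dienol ether. This is fluoride-induced regiospecific enolate generation, and it gives the tris(dimethylamino)sulfonium dienolate F1.
- The medium holds no amine and no ketone that could relay the charge to C5 and so open the epoxide by β-elimination.
- C9 of F1 then opens the epoxide at C4 in an enolate–epoxide 4-exo-tet closure of the type established for cyclobutyl carbinols (epoxynitrile and epoxy ketone cyclisations). Attack through C7 would have to build a cyclobutanone.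
- Aqueous NH4Cl gives 25.

**Step 8 (key step).**
- What may go wrong: the dienoyl chromophore may spend the absorbed light on Z/E isomerisation and photoenolisation. Cycloaddition would then be slow and secondary photolysis of the cyclohexenone product could take over. The C3 silyloxy group, which sits on the face being attacked, may also erode facial selectivity.
- Fallback (C7=C8 is taken out of the chromophore and restored after the fragmentation): it sets out from 4 and 7 and comes back at 14.
- Copper-catalysed β-borylation of 4 (B2pin2, CuCl, NaOtBu, DPEphos, MeOH, THF) gives the tertiary boronate F2, and NaBO3·4H2O gives the tertiary alcohol F3.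
- Et3SiOTf/2,6-lutidine gives the silyl ether F4, and iBu2AlH at −78 °C gives the aldehyde F5.
- The operations of steps 5 to 7 (Me2CuLi on 7, capture with F5, IBX, AcCl/pyridine) give the aldol F6, the diketone F7 and the enol acetate F8. The only chromophore of F8 is the β-acetoxy enone.
- Irradiation as in step 8 gives the photoadduct F9, and K2CO3/MeOH gives the β-silyloxy dione F10.
- Catalytic TsOH in toluene removes triethylsilanol across C7-C8 and gives 14. C8 is an inconsequential epimer mixture up to that point.

**Step 14 (dehydration).**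
- What may go wrong: the syn elimination may take the cis hydrogen on C2 instead of H4, or the new double bond may drift into conjugation with C6=O.
- Fallback (inversion followed by anti elimination): it sets out from 19 and comes back at 21.
- Appel-type iodination (I2, PPh3, imidazole, toluene) replaces the lower-face hydroxyl with inversion and gives the upper-face iodide F11. In F11, H4 is antiperiplanar to the leaving group.
- Brief treatment with DBU in toluene then effects Zaitsev-oriented E2 elimination to 21.

## Further compounds

F1 | step 17 | tris(dimethylamino)sulfonium dienolate of 22 | CN(C)[S+](N(C)C)N(C)C.C=C(C)C(=O)O[C@@H]1C[C@H]3O[C@@]3(C)[C@@H]2C([O-])=CC(C)=C[C@@H]2C1(C)C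
F2 | step 8 | methyl 3,6-dimethyl-3-(4,4,5,5-tetramethyl-1,3,2-dioxaborolan-2-yl)hept-5-enoate | COC(=O)CC(C)(CC=C(C)C)B1OC(C)(C)C(C)(C)O1
F3 | step 8 | methyl 3-hydroxy-3,6-dimethylhept-5-enoate | COC(=O)CC(C)(O)CC=C(C)C
F4 | step 8 | methyl 3,6-dimethyl-3-(triethylsilyloxy)hept-5-enoate | COC(=O)CC(C)(CC=C(C)C)O[Si](CC)(CC)CC
F5 | step 8 | 3,6-dimethyl-3-(triethylsilyloxy)hept-5-enal | O=CCC(C)(CC=C(C)C)O[Si](CC)(CC)CC
F6 | step 8 | aldol adduct of 8 and F5 | O=C1C[C@@H](O[Si](C)(C)C(C)(C)C)[C@H](C)[C@H]1C(O)CC(C)(CC=C(C)C)O[Si](CC)(CC)CC
F7 | step 8 | 1,3-diketone with masked C7-C8 | O=C1C[C@@H](O[Si](C)(C)C(C)(C)C)[C@H](C)C1C(=O)CC(C)(CC=C(C)C)O[Si](CC)(CC)CC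
F8 | step 8 | ring enol acetate with masked C7-C8 | CC(=O)OC1=C(C(=O)CC(C)(CC=C(C)C)O[Si](CC)(CC)CC)[C@@H](C)[C@H](O[Si](C)(C)C(C)(C)C)C1
F9 | step 8 | photoadduct acetate with masked C7-C8 | CC(=O)O[C@]12C[C@@H](O[Si](C)(C)C(C)(C)C)[C@H](C)[C@@]1(C(=O)CC(C)(O[Si](CC)(CC)CC)C3)[C@H]3C2(C)C
F10 | step 8 | cis-fused 8-triethylsilyloxy-3-silyloxyhimachalane-1,6-dione | O=C1C[C@@H](O[Si](C)(C)C(C)(C)C)[C@H](C)[C@@H]2C(=O)CC(C)(O[Si](CC)(CC)CC)C[C@@H]2C1(C)C
F11 | step 14 | upper-face C3 iodide of 19 | C=C(C)C(=O)O[C@@H]1C[C@H](I)[C@H](C)[C@@H]2C(=O)C=C(C)C[C@@H]2C1(C)C
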